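**Retrosynthetic overview**
- Feature: ring A is a benzene fused to the dihydrofuran through O1–C7a and C3–C3a and carries only the C5 side chain, so its six carbons are cut into three alkynes: C7a≡C7 (an ynol ether on O1), C3a≡C4 (an alkyne on C3) and C5≡C6 (an enyne that brings the whole side chain).
- End game: allylic alcohol from the cinnamate (hydride reduction); C7–H from C7–SiEt3 and CH2OH from CH2OPMB in one acid step.
- Key disconnection: rhodium-catalysed [2+2+2] of the silyl ynol ether diyne with ethyl (E)-pent-2-en-4-ynoate forms C3a–C7a, C4–C5 and C6–C7. The dihydrofuran ring closes first (oxidative coupling) and ring A second (insertion and reductive elimination), in the same catalytic cycle.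
- Diyne from the anti homopropargylic alcohol by O-dichlorovinylation, elimination to the lithium alkoxyacetylide, C-silylation and selective alkyne unmasking.
- Anti alcohol (C2 and C3 of the target) from 3,4,5-trimethoxybenzaldehyde and an (R)-propargylic mesylate by allenylzinc addition; the mesylate from an ynone by asymmetric transfer hydrogenation.

Key step: step 11

**Remarks on the chemistry**
- Assumption: (4-methoxybenzyloxy)acetaldehyde, 3-(trimethylsilyl)propynal and triethyl phosphonoacetate are bought.
- The CH2O arm on C3 is carried as a PMB ether. The potassium alkoxide needed for O-dichlorovinylation sits 1,3 to it, and a silyl ether there would migrate.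
- The ynol ether carries SiEt3 and the other alkyne SiMe3. Both alkynes are silylated when the lithium alkoxyacetylide is made, and only a size difference lets carbonate/methanol free the carbon-bound alkyne alone.
- The side chain enters as the enoate and is reduced last. The acid that removes the C7 silane would ionise a p-alkoxycinnamyl ether or alcohol, but not a cinnamate.

**Route**

Step 1
Reactants: 1 (4-methoxybenzyloxy)acetaldehyde; 2 trimethylsilylacetylene
Product: 4 rac-1-(4-methoxybenzyloxy)-4-(trimethylsilyl)but-3-yn-2-ol, via lithium (trimethylsilyl)acetylide 3 (not isolated)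
Conditions: 2, n-BuLi, THF, −78 °C; then 1, −78 to 0 °C; aq NH4Cl
Reagents that add atoms: none
Why: 1,2-addition of a lithium acetylide to an aldehyde; the carbinol centre is made racemic on purpose, since step 2 erases it and step 3 resets it.

Step 2
Reactants: 4 rac-1-(4-methoxybenzyloxy)-4-(trimethylsilyl)but-3-yn-2-ol
Product: 5 1-(4-methoxybenzyloxy)-4-(trimethylsilyl)but-3-yn-2-one
Conditions: Dess–Martin periodinane, CH2Cl2, 0 °C to rt
Reagents that add atoms: none
Why: Dess–Martin oxidation of a secondary propargylic alcohol under neutral conditions should leave the PMB ether and the alkynylsilane untouched.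

Step 3
Reactants: 5 1-(4-methoxybenzyloxy)-4-(trimethylsilyl)but-3-yn-2-one
Product: 6 (R)-1-(4-methoxybenzyloxy)-4-(trimethylsilyl)but-3-yn-2-ol
Conditions: Ru[(S,S)-TsDPEN](p-cymene) (1 mol%), i-PrOH, rt
Reagents that add atoms: none
Why: Noyori asymmetric transfer hydrogenation of an alkynyl ketone; the alkyne plays the role of the aryl group in the transition state, so the (S,S)-catalyst that gives (S)-alcohols from but-3-yn-2-ones should attack the same face here, and the carbinol is labelled R only because CH2OPMB outranks the alkyne.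

Step 4
Reactants: 6 (R)-1-(4-methoxybenzyloxy)-4-(trimethylsilyl)but-3-yn-2-ol
Product: 7 (R)-1-(4-methoxybenzyloxy)-4-(trimethylsilyl)but-3-yn-2-yl methanesulfonate
Conditions: MsCl, Et3N, CH2Cl2, −78 to 0 °C; used crude
Reagents that add atoms: methanesulfonyl chloride, CS(=O)(=O)Cl
Why: O-sulfonylation (mesylation) with retention at carbon installs the leaving group for the anti SN2′ oxidative addition of step 5.

Step 5
Reactants: 7 (R)-1-(4-methoxybenzyloxy)-4-(trimethylsilyl)but-3-yn-2-yl methanesulfonate; 8 3,4,5-trimethoxybenzaldehyde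
Product: 10 (1R,2S)-2-[(4-methoxybenzyloxy)methyl]-1-(3,4,5-trimethoxyphenyl)-4-(trimethylsilyl)but-3-yn-1-ol, via allenyl(ethyl)zinc reagent 9 (not isolated)
Conditions: Pd(OAc)2 (5 mol%), PPh3 (5 mol%), Et2Zn (3 equiv), THF, −78 to −20 °C; aq NH4Cl
Reagents that add atoms: none
Why: Marshall propargylation: zerovalent palladium displaces the mesylate anti in an SN2′ sense, transmetalation to zinc with retention gives the axially chiral allenylzinc, and its cyclic SE2′ addition to the aldehyde with the aryl group turned away from the CH2OPMB arm sets C1 (R) and C2 (S) together as the anti pair.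

Step 6
Reactants: 10 (1R,2S)-2-[(4-methoxybenzyloxy)methyl]-1-(3,4,5-trimethoxyphenyl)-4-(trimethylsilyl)but-3-yn-1-ol; 11 trichloroethylene
Product: 14 (E)-1,2-dichlorovinyl ether of 10, via potassium alkoxide of 10 12 (not isolated), via dichloroacetylene 13 (not isolated)
Conditions: KH, THF, 0 °C; then ClCH=CCl2, −50 °C to rt
Reagents that add atoms: none
Why: O-dichlorovinylation of an alkoxide with trichloroethylene: the alkoxide eliminates HCl from the reagent, adds anti to the dichloroacetylene so formed, and the vinyl anion is protonated to the (E)-dichlorovinyl ether without touching either stereocentre.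

Step 7
Reactants: 14 (E)-1,2-dichlorovinyl ether of 10
Product: 17 (1R,2S)-2-[(4-methoxybenzyloxy)methyl]-1-(3,4,5-trimethoxyphenyl)-4-(trimethylsilyl)but-3-ynyl (triethylsilyl)ethynyl ether, via chloroethynyl ether 15 (not isolated), via lithium alkynyl ether 16 (not isolated)
Conditions: n-BuLi (2.3 equiv), THF, −78 to −40 °C; then Et3SiCl, −78 to 0 °C; quick filtration through Et3N-deactivated silica, stored cold
Reagents that add atoms: chlorotriethylsilane, CC[Si](Cl)(CC)CC
Why: Dichlorovinyl ether to ynol ether by elimination and lithium–chlorine exchange: deprotonation and loss of LiCl give the chloroalkynyl ether, exchange gives the lithium alkoxyacetylide, and C-silylation caps it with a group that is bulkier and far less base-labile than the SiMe3 on the other alkyne.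

Step 8
Reactants: 17 (1R,2S)-2-[(4-methoxybenzyloxy)methyl]-1-(3,4,5-trimethoxyphenyl)-4-(trimethylsilyl)but-3-ynyl (triethylsilyl)ethynyl ether
Product: 18 (1R,2S)-2-[(4-methoxybenzyloxy)methyl]-1-(3,4,5-trimethoxyphenyl)but-3-ynyl (triethylsilyl)ethynyl ether
Conditions: K2CO3 (0.3 equiv), MeOH/THF, 0 °C, stopped when 17 is consumed
Reagents that add atoms: none
Why: Base-catalysed methanolysis of an alkynylsilane (protodesilylation) is strongly retarded by the ethyl groups on silicon, so the SiMe3 on the carbon-bound alkyne should be removed while the SiEt3 on the ynol ether stays; ynol ethers tolerate base.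

Step 9
Reactants: 19 3-(trimethylsilyl)propynal; 20 triethyl phosphonoacetate
Product: 22 ethyl (E)-5-(trimethylsilyl)pent-2-en-4-ynoate, via sodium phosphonate carbanion 21 (not isolated)
Conditions: 20, NaH, THF, 0 °C; then 19, 0 °C to rt
Reagents that add atoms: none
Why: Horner–Wadsworth–Emmons olefination of a non-enolisable ynal with a stabilised phosphonate anion should give the (E)-enoate.

Step 10
Reactants: 22 ethyl (E)-5-(trimethylsilyl)pent-2-en-4-ynoate
Product: 23 ethyl (E)-pent-2-en-4-ynoate
Conditions: K2CO3 (cat.), EtOH, 0 °C, short contact; kept as a cold solution and used at once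
Reagents that add atoms: none
Why: Carbonate-catalysed ethanolysis of the alkynyl–silicon bond (protodesilylation) frees the terminal alkyne, and ethanol as solvent avoids transesterification.

Step 11
Reactants: 18 (1R,2S)-2-[(4-methoxybenzyloxy)methyl]-1-(3,4,5-trimethoxyphenyl)but-3-ynyl (triethylsilyl)ethynyl ether; 23 ethyl (E)-pent-2-en-4-ynoate
Product: 24 ethyl (E)-3-[(2R,3S)-3-[(4-methoxybenzyloxy)methyl]-7-(triethylsilyl)-2-(3,4,5-trimethoxyphenyl)-2,3-dihydro-1-benzofuran-5-yl]prop-2-enoate
Conditions: RhCl(PPh3)3 (10 mol%), 23 (4 equiv), toluene, 25 to 40 °C, 18 added slowly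
Reagents that add atoms: none
Why: Monovalent rhodium binds the two tethered alkynes of 18 and couples them oxidatively to a trivalent rhodacyclopentadiene, which forms C3a–C7a and so closes the dihydrofuran ring as the five-membered ring fused to the metallacycle; coordination and insertion of the alkyne of 23 followed by reductive elimination form C4–C5 and C6–C7 and close ring A as the six-membered carbocycle of an overall [2+2+2] cycloaddition. The closest known reactions are the RhCl(PPh3)3-catalysed cyclotrimerisations of ynamide-tethered 1,6-diynes with monoalkynes to indolines and of aryl alkynyl ether diynes to dibenzofurans, and an alkyl silyl ynol ether in the tether is the only change. No stereocentre is formed, and C2 and C3 lie outside the reacting atoms, so the anti pair of 10 becomes the 2,3-trans pattern unchanged. The step needs the vinyl-bearing alkyne carbon of 23 to bond to C4 and not to C7: the SiEt3 group on the rhodium-bound C7 crowds that side, so the substituted carbon should go to the unhindered C4–H terminus and the chain should end at C5, para to O1. Cross-selectivity over self-trimerisation of 23 rests on the tether, which makes the first coupling intramolecular, and on slow addition of 18 to an excess of 23; the conjugated alkene of 23 is a poorer ligand than its alkyne and should stay out. The temperature is held at or below 40 °C because a secondary benzylic ynol ether can lose a ketene by a retro-ene path or rearrange sigmatropically on heating.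

Step 12
Reactants: 24 ethyl (E)-3-[(2R,3S)-3-[(4-methoxybenzyloxy)methyl]-7-(triethylsilyl)-2-(3,4,5-trimethoxyphenyl)-2,3-dihydro-1-benzofuran-5-yl]prop-2-enoate
Product: 25 ethyl (E)-3-[(2R,3S)-3-(hydroxymethyl)-2-(3,4,5-trimethoxyphenyl)-2,3-dihydro-1-benzofuran-5-yl]prop-2-enoate
Conditions: CF3CO2H/CH2Cl2 (1:1), anisole (10 equiv), 0 °C to rt; aq NaHCO3/EtOH wash
Reagents that add atoms: none
Why: Acid-mediated ipso-protodesilylation (electrophilic aromatic substitution at C7, which is ortho to O1 and helped by the β-silicon effect) and acidolysis of the PMB ether with anisole as cation trap run in the same medium, and the cinnamate is not ionised by CF3CO2H.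

Step 13
Reactants: 25 ethyl (E)-3-[(2R,3S)-3-(hydroxymethyl)-2-(3,4,5-trimethoxyphenyl)-2,3-dihydro-1-benzofuran-5-yl]prop-2-enoate
Product: 26 (E)-3-[(2R,3S)-3-(hydroxymethyl)-2-(3,4,5-trimethoxyphenyl)-2,3-dihydro-1-benzofuran-5-yl]prop-2-en-1-ol (CNP0077408.1)
Conditions: i-Bu2AlH (4 equiv), CH2Cl2, −78 °C; Rochelle salt work-up
Reagents that add atoms: none
Why: 1,2-Reduction of an α,β-unsaturated ester by i-Bu2AlH should stop at the (E)-allylic alcohol and touches neither stereocentre.

**Compound list**
1 | (4-methoxybenzyloxy)acetaldehyde | O=CCOCc1ccc(OC)cc1 | starting material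
2 | trimethylsilylacetylene | C#C[Si](C)(C)C | starting material
3 | lithium (trimethylsilyl)acetylide | [Li]C#C[Si](C)(C)C | intermediate
4 | rac-1-(4-methoxybenzyloxy)-4-(trimethylsilyl)but-3-yn-2-ol | C[Si](C)(C)C#CC(O)COCc1ccc(OC)cc1 | intermediate
5 | 1-(4-methoxybenzyloxy)-4-(trimethylsilyl)but-3-yn-2-one | C[Si](C)(C)C#CC(=O)COCc1ccc(OC)cc1 | intermediate
6 | (R)-1-(4-methoxybenzyloxy)-4-(trimethylsilyl)but-3-yn-2-ol | C[Si](C)(C)C#C[C@@H](O)COCc1ccc(OC)cc1 | intermediate
7 | (R)-1-(4-methoxybenzyloxy)-4-(trimethylsilyl)but-3-yn-2-yl methanesulfonate | C[Si](C)(C)C#C[C@@H](OS(C)(=O)=O)COCc1ccc(OC)cc1 | intermediate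
8 | 3,4,5-trimethoxybenzaldehyde | COc1cc(C=O)cc(OC)c1OC | starting material
9 | ethyl[4-(4-methoxybenzyloxy)-1-(trimethylsilyl)buta-1,2-dienyl]zinc (axially chiral, zinc on the face opposite the departed mesylate; axis not encoded) | CC[Zn]C(=C=CCOCc1ccc(OC)cc1)[Si](C)(C)C | intermediate
10 | (1R,2S)-2-[(4-methoxybenzyloxy)methyl]-1-(3,4,5-trimethoxyphenyl)-4-(trimethylsilyl)but-3-yn-1-ol | COc1cc([C@H](O)[C@H](COCc2ccc(OC)cc2)C#C[Si](C)(C)C)cc(OC)c1OC | intermediate
11 | trichloroethylene | ClC=C(Cl)Cl | starting material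
12 | potassium alkoxide of 10 | COc1cc([C@H]([O-])[C@H](COCc2ccc(OC)cc2)C#C[Si](C)(C)C)cc(OC)c1OC.[K+] | intermediate
13 | dichloroacetylene | ClC#CCl | intermediate
14 | (E)-1,2-dichlorovinyl ether of 10 | COc1cc([C@H](O/C(Cl)=C\Cl)[C@H](COCc2ccc(OC)cc2)C#C[Si](C)(C)C)cc(OC)c1OC | intermediate
15 | chloroethynyl ether of 10 | COc1cc([C@H](OC#CCl)[C@H](COCc2ccc(OC)cc2)C#C[Si](C)(C)C)cc(OC)c1OC | intermediate
16 | lithium alkynyl ether (lithioethynyl ether of 10) | COc1cc([C@H](OC#C[Li])[C@H](COCc2ccc(OC)cc2)C#C[Si](C)(C)C)cc(OC)c1OC | intermediate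
17 | (1R,2S)-2-[(4-methoxybenzyloxy)methyl]-1-(3,4,5-trimethoxyphenyl)-4-(trimethylsilyl)but-3-ynyl (triethylsilyl)ethynyl ether | COc1cc([C@H](OC#C[Si](CC)(CC)CC)[C@H](COCc2ccc(OC)cc2)C#C[Si](C)(C)C)cc(OC)c1OC | intermediate
18 | (1R,2S)-2-[(4-methoxybenzyloxy)methyl]-1-(3,4,5-trimethoxyphenyl)but-3-ynyl (triethylsilyl)ethynyl ether | COc1cc([C@H](OC#C[Si](CC)(CC)CC)[C@H](COCc2ccc(OC)cc2)C#C)cc(OC)c1OC | intermediate
19 | 3-(trimethylsilyl)propynal | O=CC#C[Si](C)(C)C | starting material
20 | triethyl phosphonoacetate | CCOC(=O)CP(=O)(OCC)OCC | starting material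
21 | sodium salt of the triethyl phosphonoacetate carbanion | CCOC(=O)[CH-]P(=O)(OCC)OCC.[Na+] | intermediate
22 | ethyl (E)-5-(trimethylsilyl)pent-2-en-4-ynoate | CCOC(=O)/C=C/C#C[Si](C)(C)C | intermediate
23 | ethyl (E)-pent-2-en-4-ynoate | CCOC(=O)/C=C/C#C | intermediate
24 | ethyl (E)-3-[(2R,3S)-3-[(4-methoxybenzyloxy)methyl]-7-(triethylsilyl)-2-(3,4,5-trimethoxyphenyl)-2,3-dihydro-1-benzofuran-5-yl]prop-2-enoate | COc1cc([C@@H]2Oc3c([Si](CC)(CC)CC)cc(/C=C/C(=O)OCC)cc3[C@H]2COCc4ccc(OC)cc4)cc(OC)c1OC | intermediate
25 | ethyl (E)-3-[(2R,3S)-3-(hydroxymethyl)-2-(3,4,5-trimethoxyphenyl)-2,3-dihydro-1-benzofuran-5-yl]prop-2-enoate | COc1cc([C@@H]2Oc3ccc(/C=C/C(=O)OCC)cc3[C@H]2CO)cc(OC)c1OC | intermediate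
26 | (E)-3-[(2R,3S)-3-(hydroxymethyl)-2-(3,4,5-trimethoxyphenyl)-2,3-dihydro-1-benzofuran-5-yl]prop-2-en-1-ol | COc1cc([C@@H]2Oc3ccc(/C=C/CO)cc3[C@H]2CO)cc(OC)c1OC | target

**Step count**
Total: 13 steps. Longest linear sequence: 11 steps (steps 1–8, then 11–13); steps 9–10 make the enynoate in a side branch.

**Three steps most likely to fail**

1. Step 11. What may go wrong: oxidative coupling at the silyl-capped ynol ether may be slow, so that thermal fragmentation of the ynol ether and self-trimerisation of the enynoate overtake the cross-cycloaddition; the insertion may also lose its regiocontrol. Fallback (sets out from 8, comes back at 26): ring A is bought instead of built, and the dihydrofuran is closed by a carbene C–H insertion.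
   - 8 is reduced (NaBH4, MeOH) to 3,4,5-trimethoxybenzyl alcohol F1.
   - Mitsunobu etherification (PPh3, DIAD, THF) with purchased methyl 2-(5-bromo-2-hydroxyphenyl)acetate gives methyl 2-[5-bromo-2-(3,4,5-trimethoxybenzyloxy)phenyl]acetate F2.
   - Diazo transfer (4-acetamidobenzenesulfonyl azide, DBU, MeCN) gives methyl 2-diazo-2-[5-bromo-2-(3,4,5-trimethoxybenzyloxy)phenyl]acetate F3.
   - Intramolecular insertion of the rhodium carbene into the benzylic ether C–H bond gives methyl (2R,3S)-5-bromo-2-(3,4,5-trimethoxyphenyl)-2,3-dihydro-1-benzofuran-3-carboxylate (cis) F4. The catalyst is the enantiomer of dirhodium tetrakis(N-phthaloyl-tert-leucinate), Rh2(PTTL)4, that leads to the 2R series (toluene, −60 °C).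
   - NaOMe in MeOH epimerises C3 to methyl (2R,3R)-5-bromo-2-(3,4,5-trimethoxyphenyl)-2,3-dihydro-1-benzofuran-3-carboxylate (trans) F5.
   - Heck coupling with ethyl acrylate (Pd(OAc)2, P(o-tol)3, Et3N, DMF, 100 °C) gives methyl (2R,3R)-5-[(E)-3-ethoxy-3-oxoprop-1-enyl]-2-(3,4,5-trimethoxyphenyl)-2,3-dihydro-1-benzofuran-3-carboxylate F6.
   - i-Bu2AlH reduces both esters of F6 to 26.

2. Step 6. What may go wrong: the alkynyl SiMe3 group may transfer to the potassium alkoxide, and a hindered benzylic alkoxide may capture dichloroacetylene only slowly. Fallback (sets out from 10, comes back at 16 and so at 17): the two carbons are attached without ever forming the alkoxide.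
   - 10 is formylated (acetic formic anhydride, pyridine, 0 °C) to the formate of 10, F7.
   - Ramirez-type dibromomethylenation of the formate carbonyl (PPh3, CBr4, CH2Cl2) gives the 2,2-dibromovinyl ether of 10, F8.
   - n-BuLi (THF, −78 to −40 °C) takes F8 by elimination and lithium–bromine exchange to the lithium alkynyl ether 16, which is silylated as in step 7.

3. Step 5. What may go wrong: anti/syn selectivity may erode with an aromatic aldehyde, and the alkoxymethyl-substituted allenylmetal may undergo β-elimination. Fallback (sets out from 6, comes back at 10): the allenylmetal is made as an isolable boronate, whose shorter B–O and B–C bonds give a tighter cyclic transition state.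
   - 6 is converted (ClCO2Me, pyridine) into (R)-1-(4-methoxybenzyloxy)-4-(trimethylsilyl)but-3-yn-2-yl methyl carbonate F9.
   - Copper-catalysed anti-SN2′ borylation (CuOtBu, Xantphos, B2pin2, THF) gives the axially chiral pinacol [4-(4-methoxybenzyloxy)-1-(trimethylsilyl)buta-1,2-dienyl]boronate F10.
   - Allenylboration of 8 (toluene, rt to 50 °C, with a diaryl phosphoric acid as catalyst if needed) through the same closed SE2′ geometry should give 10 after work-up.

**Further compounds**
F1 | step 11 | 3,4,5-trimethoxybenzyl alcohol | COc1cc(CO)cc(OC)c1OC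
F2 | step 11 | methyl 2-[5-bromo-2-(3,4,5-trimethoxybenzyloxy)phenyl]acetate | COC(=O)Cc1cc(Br)ccc1OCc1cc(OC)c(OC)c(OC)c1
F3 | step 11 | methyl 2-diazo-2-[5-bromo-2-(3,4,5-trimethoxybenzyloxy)phenyl]acetate | COC(=O)C(=[N+]=[N-])c1cc(Br)ccc1OCc1cc(OC)c(OC)c(OC)c1
F4 | step 11 | methyl (2R,3S)-5-bromo-2-(3,4,5-trimethoxyphenyl)-2,3-dihydro-1-benzofuran-3-carboxylate (cis) | COc1cc([C@@H]2Oc3ccc(Br)cc3[C@@H]2C(=O)OC)cc(OC)c1OC
F5 | step 11 | methyl (2R,3R)-5-bromo-2-(3,4,5-trimethoxyphenyl)-2,3-dihydro-1-benzofuran-3-carboxylate (trans) | COc1cc([C@@H]2Oc3ccc(Br)cc3[C@H]2C(=O)OC)cc(OC)c1OC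
F6 | step 11 | methyl (2R,3R)-5-[(E)-3-ethoxy-3-oxoprop-1-enyl]-2-(3,4,5-trimethoxyphenyl)-2,3-dihydro-1-benzofuran-3-carboxylate | COc1cc([C@@H]2Oc3ccc(/C=C/C(=O)OCC)cc3[C@H]2C(=O)OC)cc(OC)c1OC
F7 | step 6 | formate of 10 | COc1cc([C@H](OC=O)[C@H](COCc2ccc(OC)cc2)C#C[Si](C)(C)C)cc(OC)c1OC
F8 | step 6 | 2,2-dibromovinyl ether of 10 | COc1cc([C@H](OC=C(Br)Br)[C@H](COCc2ccc(OC)cc2)C#C[Si](C)(C)C)cc(OC)c1OC
F9 | step 5 | (R)-1-(4-methoxybenzyloxy)-4-(trimethylsilyl)but-3-yn-2-yl methyl carbonate | C[Si](C)(C)C#C[C@@H](OC(=O)OC)COCc1ccc(OC)cc1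
F10 | step 5 | pinacol [4-(4-methoxybenzyloxy)-1-(trimethylsilyl)buta-1,2-dienyl]boronate (axially chiral; axis not encoded) | CC1(C)OB(OC1(C)C)C(=C=CCOCc2ccc(OC)cc2)[Si](C)(C)C
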